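**Retrosynthetic overview**
1. The 5,6-epoxide, the C2/C3 diol and the acetates come last, on a (2Z,5Z)-cyclodecadiene. The ten-membered ring is closed by ring-closing metathesis at C2=C3, and C5=C6 is built by Stork–Zhao/Stille chemistry on a C6 aldehyde.
2. The γ-lactone (O–C7–C8–C17–C19) is cut at C19–C17 and O–C7. Its O–C19(=O) unit bridges C7 and the carbinol carbon C17, which are 1,3-related across C8. C19 can therefore sit on the C17 oxygen as a diethylcarbamate, shift onto C17 (1,2-carbamoyl shift), and its carbonyl oxygen then closes on the allylic epoxide carbon C7. The 8,9-diol follows by syn-dihydroxylation of the C8=C9 alkene that remains.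
3. The key precursor (allylic carbamate and vinyl epoxide on a C8=C9 alkene) is built on the ring-A aldehyde: alkyne formation, alkynylation (C17), trans-hydrostannation, acylation and CBS reduction (C7).
4. Ring A (C1, C10–C14) comes from an epoxide-initiated cation–olefin cyclisation of a vinyl epoxide made from geranyl acetate (Sharpless epoxidation sets the absolute configuration), then directed epoxidation/reductive opening (C11, C12) and inversion at C14.
5. Ring order: cyclohexane, then γ-lactone, then ten-membered carbocycle, then oxirane.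

Key step: step 21

Remark: briarane numbering (C1–C20; lactone C7–O–C19(=O)–C17(C18)–C8) is used for all intermediates; on the cyclohexane ring β is the face of the C15 methyl group.
Assumption: (S,S)-ProPhenol is taken as the ligand antipode that gives the (17R)-carbinol in step 15; if the sense of induction is the opposite, (R,R)-ProPhenol is used.

Step 1
Reactants: 1 geranyl acetate
Product: 2 (2E,6E)-8-hydroxygeranyl acetate
Conditions: SeO2 (cat.), t-BuOOH, salicylic acid (cat.), CH2Cl2, 23 °C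
Reagents that add atoms: tert-butyl hydroperoxide, CC(C)(C)OO
Why: Catalytic SeO2/t-BuOOH allylic hydroxylation (Sharpless–Umbreit) should be selective for the (E)-methyl group of the distal trisubstituted alkene, because the 2,3-alkene is deactivated by the allylic acetate.

Step 2
Reactants: 2 (2E,6E)-8-hydroxygeranyl acetate
Product: 3 (6R,7R)-6,7-epoxy-8-hydroxygeranyl acetate
Conditions: Ti(OiPr)4 (cat.), D-(−)-diethyl tartrate (cat.), t-BuOOH, 4 Å MS, CH2Cl2, −20 °C
Reagents that add atoms: tert-butyl hydroperoxide, CC(C)(C)OO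
Why: Sharpless asymmetric epoxidation of the primary allylic alcohol with D-(−)-tartrate should give the (6R,7R)-epoxide, which later fixes the absolute configuration of ring A.

Step 3
Reactants: 3 (6R,7R)-6,7-epoxy-8-hydroxygeranyl acetate
Product: 4 (6R,7S)-6,7-epoxy-8-oxogeranyl acetate (epoxide unchanged; descriptor changes by priority only)
Conditions: TEMPO (cat.), PhI(OAc)2, CH2Cl2, 23 °C
Reagents that add atoms: none
Why: TEMPO/PhI(OAc)2 oxidation should convert the primary epoxy alcohol to the aldehyde without touching the epoxide or the alkene.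

Step 4
Reactants: 4 (6R,7S)-6,7-epoxy-8-oxogeranyl acetate
Product: 5 (2E)-3-methyl-5-[(2R,3R)-3-methyl-3-vinyloxiran-2-yl]pent-2-enyl acetate
Conditions: Ph3PCH3Br, KHMDS, THF, −78 → 0 °C
Reagents that add atoms: methyltriphenylphosphonium bromide, C[P+](c1ccccc1)(c1ccccc1)c1ccccc1.[Br-]
Why: Wittig methylenation of the non-enolisable epoxy aldehyde should install the future C2=C3 vinyl group and make the epoxide carbon a tertiary, allylic cation precursor.

Step 5
Reactants: 5 vinyl epoxide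
Product: 6 [(1S,5R,6R)-5-hydroxy-2,6-dimethyl-6-vinylcyclohex-2-en-1-yl]methyl acetate (ring A: C9 acetate, Δ11, 14β-OH, 1β-methyl, 1α-vinyl, H-10α)
Conditions: MeAlCl2, CH2Cl2, −78 °C
Reagents that add atoms: none
Why: In this epoxide-initiated cation–olefin cyclisation through a chair transition state the alkene should attack C1 anti to the epoxide oxygen (inversion), the (E)-alkene places C9 equatorial (C2 and C9 trans), the C14 oxygen is retained (β), and Zaitsev loss of H-12 gives the Δ11 alkene.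

Step 6
Reactants: 6 ring-A cyclohexenol
Product: 7 11β,12β-epoxide of 6
Conditions: VO(acac)2 (cat.), t-BuOOH, CH2Cl2, 0 → 23 °C
Reagents that add atoms: tert-butyl hydroperoxide, CC(C)(C)OO
Why: Vanadium-catalysed epoxidation directed by the homoallylic 14β-hydroxyl should deliver oxygen syn to it and leave the undirected monosubstituted vinyl group alone.

Step 7
Reactants: 7 11β,12β-epoxide
Product: 8 12β,14β-diol with 11β-methyl (H-11α)
Conditions: Cp2TiCl2 (cat.), Mn, 2,4,6-collidine·HCl, 1,4-cyclohexadiene, THF, 23 °C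
Reagents that add atoms: none
Why: Titanocene(III)-catalysed reductive epoxide opening (Nugent–RajanBabu/Gansäuer) gives the tertiary C11 radical and the C12 titanium alkoxide, and hydrogen-atom transfer anti to the bulky 12β-titanoxy group and the axial C15 methyl should set H-11α while C12–O is retained.

Step 8
Reactants: 8 12β,14β-diol
Product: 9 12-O-TBS ether of 8
Conditions: TBSCl, imidazole, DMF, 0 °C
Reagents that add atoms: tert-butyldimethylsilyl chloride, CC(C)(C)[Si](C)(C)Cl
Why: Silylation should be selective for the 12β-hydroxyl because the 14-hydroxyl is neopentylic (next to quaternary C1).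

Step 9
Reactants: 9 12-O-TBS ether
Product: 10 14-ketone
Conditions: TPAP (cat.), NMO, 4 Å MS, CH2Cl2, 23 °C
Reagents that add atoms: none
Why: Ley–Griffith oxidation should convert the remaining secondary alcohol to the ketone under neutral conditions that the acetate and silyl ether tolerate.

Step 10
Reactants: 10 14-ketone
Product: 11 14α-alcohol (C14 inverted)
Conditions: L-Selectride, THF, −78 °C
Reagents that add atoms: none
Why: The bulky hydride should attack the ketone next to quaternary C1 from the equatorial direction and give the axial 14α-alcohol (as with 3-keto-4,4-dimethyl triterpenoids), while the acetate survives at −78 °C.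

Step 11
Reactants: 11 14α-alcohol
Product: 12 14-O-TES, 12-O-TBS acetate
Conditions: TESOTf, 2,6-lutidine, CH2Cl2, −78 → 0 °C
Reagents that add atoms: triethylsilyl trifluoromethanesulfonate, CC[Si](CC)(CC)OS(=O)(=O)C(F)(F)F
Why: The silyl triflate should silylate the hindered axial alcohol, giving a group that can later be removed in the presence of the TBS ether.

Step 12
Reactants: 12 bis-silyl acetate
Product: 13 C9 primary alcohol
Conditions: K2CO3 (cat.), MeOH, 0 °C
Reagents that add atoms: none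
Why: Mild transesterification should remove the primary acetate and leave both silyl ethers.

Step 13
Reactants: 13 C9 alcohol
Product: 14 C9 aldehyde
Conditions: TEMPO (cat.), PhI(OAc)2, CH2Cl2, 23 °C
Reagents that add atoms: none
Why: TEMPO/PhI(OAc)2 oxidation of the only free (primary) alcohol should give the aldehyde.

Step 14
Reactants: 14 C9 aldehyde
Product: 15 terminal alkyne (C9≡C8)
Conditions: dimethyl (1-diazo-2-oxopropyl)phosphonate, K2CO3, MeOH, 0 → 23 °C
Reagents that add atoms: dimethyl (1-diazo-2-oxopropyl)phosphonate, COP(=O)(OC)C(=[N+]=[N-])C(C)=O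
Why: Seyferth–Gilbert homologation with the Ohira–Bestmann reagent should add C8 as the alkyne terminus, and any epimerisation at C10 leads to the favoured equatorial isomer.

Step 15
Reactants: 15 terminal alkyne
Product: 16 (17R)-propargylic alcohol
Conditions: (S,S)-ProPhenol (cat.), Me2Zn, Ph3P=O (cat.), toluene; MeCHO, 0 °C
Reagents that add atoms: acetaldehyde, CC=O
Why: Zinc–ProPhenol catalysed enantioselective alkynylation of acetaldehyde (Trost) should create the C17 carbinol under catalyst control.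

Step 16
Reactants: 16 (17R)-propargylic alcohol
Product: 17 (17R)-C8-stannyl allylic alcohol (C8=C9, tin cis to C10)
Conditions: [Cp*RuCl]4 (cat.), Bu3SnH, CH2Cl2, 23 °C
Reagents that add atoms: tributyltin hydride, CCCC[SnH](CCCC)CCCC
Why: Hydroxyl-directed ruthenium-catalysed trans-hydrostannation (Fürstner) should place tin on the proximal carbon C8 and hydrogen anti on C9, which fixes the C8=C9 geometry.

Step 17
Reactants: 17 stannyl allylic alcohol
Product: 18 N,N-diethylcarbamate of 17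
Conditions: NaH, Et2NCOCl, THF, 0 → 23 °C
Reagents that add atoms: N,N-diethylcarbamoyl chloride, CCN(CC)C(Cl)=O
Why: O-Carbamoylation of the sodium alkoxide should install the group that later supplies C19 and the lactone ring oxygen.

Step 18
Reactants: 18 stannyl carbamate
Product: 19 α-chloro enone (C7 ketone, C6 chloride; C7 cis to C10)
Conditions: ClCH2COCl, Pd2(dba)3 (cat.), P(2-furyl)3 (cat.), toluene, 50 °C
Reagents that add atoms: chloroacetyl chloride, ClCC(Cl)=O
Why: Stille acylation of the alkenylstannane should proceed with retention of alkene geometry and introduce C7 and C6.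

Step 19
Reactants: 19 α-chloro enone
Product: 20 (7S,17R)-chlorohydrin
Conditions: (S)-Me-CBS (cat.), catecholborane, toluene, −78 °C
Reagents that add atoms: none
Why: Corey–Bakshi–Shibata reduction (alkenyl group large, CH2Cl small) should set the (7S)-carbinol, and catecholborane leaves the alkenes alone.

Step 20
Reactants: 20 chlorohydrin
Product: 21 (7S,17R)-vinyl epoxide carbamate
Conditions: K2CO3, MeOH, 0 → 23 °C
Reagents that add atoms: none
Why: Intramolecular Williamson closure of the chlorohydrin should give the terminal epoxide with retention at C7.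

Step 21
Reactants: 21 (7S,17R)-vinyl epoxide carbamate
Product: 25 (7R,17R)-17-hydroxy-β-alkylidene-γ-lactone (C6–OH free, C8=C9), via C17-lithio carbamate 22 (not isolated), via lithium alkoxide of the α-hydroxy amide 23 (not isolated), via cyclic iminium ether 24 (not isolated)
Conditions: s-BuLi, TMEDA, Et2O, −78 → −20 °C; then AcOH, THF–H2O, 23 °C
Reagents that add atoms: water, O
Why: Carbamate-directed α-lithiation should remove the allylic C17–H with retention, and lithio carbamate 22 then undergoes an anionic 1,2-carbamoyl (O→C) shift, again with retention because the acyl group is delivered through a three-centre transition state to the lithium-bearing lobe; this forms C19–C17 and frees the C17 oxygen as the alkoxide of α-hydroxy amide 23. On acidification the amide carbonyl oxygen, now 1,3 to the epoxide carbon across C8, should open the allylic epoxide at C7 in a 5-exo-tet closure with inversion to give iminium ether 24, whose hydrolysis expels diethylamine and leaves the γ-lactone. The closest known reaction types are the carbamate-to-α-hydroxy-amide rearrangement of α-lithiated O-benzyl and O-allyl carbamates and the amide-participated opening of epoxides (iminolactonisation). C17 is controlled by the (17R)-carbinol of 21 through double retention and C7 by SN2 inversion of the (7S)-epoxide carbon, so both new centres are set stereospecifically. The step needs α- rather than γ-transfer of the carbamoyl group and attack at C7 rather than C6; the first is secured by lithium chelation to the carbamate carbonyl at C17, the second by allylic activation of C7 and the preference for a five- over a six-membered iminium ether.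

Step 22
Reactants: 25 β-alkylidene lactone
Product: 26 (7S,8S,9S,17R)-6,8,9,17-tetrol lactone
Conditions: OsO4 (cat.), (DHQ)2PHAL (cat.), NMO, t-BuOH–H2O, 0 °C
Reagents that add atoms: N-methylmorpholine N-oxide, C[N+]1([O-])CCOCC1; water, O
Why: Ligand-accelerated osmium-catalysed syn-dihydroxylation of the trisubstituted C8=C9 alkene should occur on the lactone face anti to the allylic C17 hydroxyl and the C7 side chain (Kishi's rule, reinforced by the DHQ ligand), setting 8S and 9S together, while the neopentylic C1 vinyl group reacts more slowly.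

Step 23
Reactants: 26 tetrol lactone
Product: 27 8,9-acetonide
Conditions: 2,2-dimethoxypropane, PPTS (cat.), acetone, 23 °C
Reagents that add atoms: 2,2-dimethoxypropane, COC(C)(C)OC
Why: Acetonide formation on the vicinal 8,9-diol should protect the β-hydroxyl of the coming aldehyde against retro-aldol cleavage.

Step 24
Reactants: 27 acetonide
Product: 28 C6 aldehyde
Conditions: TEMPO (cat.), PhI(OAc)2, CH2Cl2, 23 °C
Reagents that add atoms: none
Why: TEMPO/PhI(OAc)2 should oxidise the primary C6 alcohol and leave the tertiary C17 hydroxyl.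

Step 25
Reactants: 28 C6 aldehyde
Product: 29 (5Z)-5-iodoalkene (iodine cis to C7)
Conditions: EtPPh3I, n-BuLi, THF; I2, −78 °C; NaHMDS; then 28, −78 → −20 °C
Reagents that add atoms: ethyltriphenylphosphonium iodide, CC[P+](c1ccccc1)(c1ccccc1)c1ccccc1.[I-]; iodine, II
Why: Stork–Zhao olefination with the α-iodo ylide should give the (Z)-iodoalkene, which places iodine (later C4) cis to C7.

Step 26
Reactants: 29 (5Z)-iodoalkene
Product: 30 (5Z)-triene (C5 carries methyl and allyl)
Conditions: allyl-SnBu3, Pd2(dba)3 (cat.), AsPh3 (cat.), CuI, DMF, 23 °C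
Reagents that add atoms: allyltributylstannane, C=CC[Sn](CCCC)(CCCC)CCCC
Why: Stille coupling should replace iodine by allyl (C4, C3) with retention of the (Z)-geometry.

Step 27
Reactants: 30 triene
Product: 31 (2Z,5Z)-macrocycle
Conditions: Grubbs II (cat.), toluene (high dilution), 80 °C
Reagents that add atoms: none
Why: Ring-closing metathesis between the two monosubstituted terminal alkenes should close the ten-membered ring, whose size enforces the (Z)-C2=C3 alkene.

Step 28
Reactants: 31 macrocycle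
Product: 32 8,9,14,17-tetrol 12-O-TBS macrocyclic diene
Conditions: PPTS, MeOH, 40 °C
Reagents that add atoms: none
Why: Mild acid methanolysis should remove the acetonide and the triethylsilyl ether and leave the TBS ether.

Step 29
Reactants: 32 macrocyclic diene
Product: 33 (5R,6S)-5,6-epoxide
Conditions: m-CPBA, NaHCO3, CH2Cl2, −20 → 0 °C
Reagents that add atoms: 3-chloroperbenzoic acid, OOC(=O)c1cccc(Cl)c1
Why: Prilezhaev epoxidation should take the more nucleophilic trisubstituted C5=C6 alkene, syn to the homoallylic 8β-hydroxyl and anti to the α-oriented lactone.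

Step 30
Reactants: 33 epoxide
Product: 34 (2R,3S)-2,3-diol
Conditions: OsO4 (cat.), NMO, acetone–H2O, 0 °C
Reagents that add atoms: N-methylmorpholine N-oxide, C[N+]1([O-])CCOCC1; water, O
Why: Upjohn syn-dihydroxylation of the remaining cis-disubstituted alkene from the exposed peripheral face of the ten-membered ring should give the 2,3-cis-diol.

Step 31
Reactants: 34 hexol
Product: 35 2,3,9,14-tetraacetate 12-O-TBS ether
Conditions: Ac2O, pyridine, DMAP (cat.), 0 → 23 °C
Reagents that add atoms: acetic anhydride, CC(=O)OC(C)=O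
Why: Acetylation should take the four secondary alcohols, the tertiary 8- and 17-hydroxyls being too hindered.

Step 32
Reactants: 35 tetraacetate silyl ether
Product: 36 CNP0287149.1 (target)
Conditions: HF·pyridine, pyridine, THF, 0 °C
Reagents that add atoms: none
Why: Buffered fluoride desilylation should free the 12-hydroxyl under conditions that the epoxide, lactone and acetates tolerate.

**Compound list**
1 | geranyl acetate | CC(=O)OC/C=C(\C)CCC=C(C)C | starting material
2 | (2E,6E)-8-hydroxygeranyl acetate | CC(=O)OC/C=C(\C)CC/C=C(\C)CO | intermediate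
3 | (6R,7R)-6,7-epoxy-8-hydroxygeranyl acetate | CC(=O)OC/C=C(\C)CC[C@H]1O[C@]1(C)CO | intermediate
4 | (6R,7S)-6,7-epoxy-8-oxogeranyl acetate | CC(=O)OC/C=C(\C)CC[C@H]1O[C@]1(C)C=O | intermediate
5 | (2E)-3-methyl-5-[(2R,3R)-3-methyl-3-vinyloxiran-2-yl]pent-2-enyl acetate | CC(=O)OC/C=C(\C)CC[C@H]1O[C@]1(C)C=C | intermediate
6 | [(1S,5R,6R)-5-hydroxy-2,6-dimethyl-6-vinylcyclohex-2-en-1-yl]methyl acetate | CC(=O)OC[C@H]1C(C)=CC[C@@H](O)[C@]1(C)C=C | intermediate
7 | 11β,12β-epoxide of 6 | CC(=O)OC[C@H]1[C@@]2(C)O[C@H]2C[C@@H](O)[C@]1(C)C=C | intermediate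
8 | 12β,14β-diol, 11β-methyl | CC(=O)OC[C@H]1[C@@H](C)[C@@H](O)C[C@@H](O)[C@]1(C)C=C | intermediate
9 | 12-O-TBS ether of 8 | CC(=O)OC[C@H]1[C@@H](C)[C@@H](O[Si](C)(C)C(C)(C)C)C[C@@H](O)[C@]1(C)C=C | intermediate
10 | 14-ketone | CC(=O)OC[C@H]1[C@@H](C)[C@@H](O[Si](C)(C)C(C)(C)C)CC(=O)[C@]1(C)C=C | intermediate
11 | 14α-alcohol | CC(=O)OC[C@H]1[C@@H](C)[C@@H](O[Si](C)(C)C(C)(C)C)C[C@H](O)[C@]1(C)C=C | intermediate
12 | 14-O-TES, 12-O-TBS acetate | CC(=O)OC[C@H]1[C@@H](C)[C@@H](O[Si](C)(C)C(C)(C)C)C[C@H](O[Si](CC)(CC)CC)[C@]1(C)C=C | intermediate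
13 | C9 alcohol | OC[C@H]1[C@@H](C)[C@@H](O[Si](C)(C)C(C)(C)C)C[C@H](O[Si](CC)(CC)CC)[C@]1(C)C=C | intermediate
14 | C9 aldehyde | O=C[C@H]1[C@@H](C)[C@@H](O[Si](C)(C)C(C)(C)C)C[C@H](O[Si](CC)(CC)CC)[C@]1(C)C=C | intermediate
15 | terminal alkyne (C9≡C8) | C#C[C@H]1[C@@H](C)[C@@H](O[Si](C)(C)C(C)(C)C)C[C@H](O[Si](CC)(CC)CC)[C@]1(C)C=C | intermediate
16 | (17R)-propargylic alcohol | C[C@@H](O)C#C[C@H]1[C@@H](C)[C@@H](O[Si](C)(C)C(C)(C)C)C[C@H](O[Si](CC)(CC)CC)[C@]1(C)C=C | intermediate
17 | (17R)-C8-stannyl allylic alcohol | C[C@@H](O)/C([Sn](CCCC)(CCCC)CCCC)=C/[C@H]1[C@@H](C)[C@@H](O[Si](C)(C)C(C)(C)C)C[C@H](O[Si](CC)(CC)CC)[C@]1(C)C=C | intermediate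
18 | N,N-diethylcarbamate of 17 | C[C@@H](OC(=O)N(CC)CC)/C([Sn](CCCC)(CCCC)CCCC)=C/[C@H]1[C@@H](C)[C@@H](O[Si](C)(C)C(C)(C)C)C[C@H](O[Si](CC)(CC)CC)[C@]1(C)C=C | intermediate
19 | α-chloro enone | C[C@@H](OC(=O)N(CC)CC)/C(C(=O)CCl)=C/[C@H]1[C@@H](C)[C@@H](O[Si](C)(C)C(C)(C)C)C[C@H](O[Si](CC)(CC)CC)[C@]1(C)C=C | intermediate
20 | (7S,17R)-chlorohydrin | C[C@@H](OC(=O)N(CC)CC)/C([C@H](O)CCl)=C/[C@H]1[C@@H](C)[C@@H](O[Si](C)(C)C(C)(C)C)C[C@H](O[Si](CC)(CC)CC)[C@]1(C)C=C | intermediate
21 | (7S,17R)-vinyl epoxide carbamate | C[C@@H](OC(=O)N(CC)CC)/C([C@H]2CO2)=C/[C@H]1[C@@H](C)[C@@H](O[Si](C)(C)C(C)(C)C)C[C@H](O[Si](CC)(CC)CC)[C@]1(C)C=C | intermediate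
22 | C17-lithio carbamate | C[C@@]([Li])(OC(=O)N(CC)CC)/C([C@H]2CO2)=C/[C@H]1[C@@H](C)[C@@H](O[Si](C)(C)C(C)(C)C)C[C@H](O[Si](CC)(CC)CC)[C@]1(C)C=C | intermediate
23 | lithium alkoxide of the (17R)-α-hydroxy-N,N-diethylamide | C[C@]([O-])(C(=O)N(CC)CC)/C([C@H]2CO2)=C/[C@H]1[C@@H](C)[C@@H](O[Si](C)(C)C(C)(C)C)C[C@H](O[Si](CC)(CC)CC)[C@]1(C)C=C.[Li+] | intermediate
24 | cyclic iminium ether, acetate salt | C[C@]1(O)C(=[N+](CC)CC)O[C@@H](CO)/C1=C\[C@H]2[C@@H](C)[C@@H](O[Si](C)(C)C(C)(C)C)C[C@H](O[Si](CC)(CC)CC)[C@]2(C)C=C.CC(=O)[O-] | intermediate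
25 | (7R,17R)-17-hydroxy-β-alkylidene-γ-lactone | C[C@]1(O)C(=O)O[C@@H](CO)/C1=C\[C@H]2[C@@H](C)[C@@H](O[Si](C)(C)C(C)(C)C)C[C@H](O[Si](CC)(CC)CC)[C@]2(C)C=C | intermediate
26 | (7S,8S,9S,17R)-6,8,9,17-tetrol lactone | C[C@]1(O)C(=O)O[C@@H](CO)[C@@]1(O)[C@@H](O)[C@H]2[C@@H](C)[C@@H](O[Si](C)(C)C(C)(C)C)C[C@H](O[Si](CC)(CC)CC)[C@]2(C)C=C | intermediate
27 | 8,9-acetonide | C[C@]1(O)C(=O)O[C@@H](CO)[C@]12OC(C)(C)O[C@H]2[C@H]3[C@@H](C)[C@@H](O[Si](C)(C)C(C)(C)C)C[C@H](O[Si](CC)(CC)CC)[C@]3(C)C=C | intermediate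
28 | C6 aldehyde | C[C@]1(O)C(=O)O[C@@H](C=O)[C@]12OC(C)(C)O[C@H]2[C@H]3[C@@H](C)[C@@H](O[Si](C)(C)C(C)(C)C)C[C@H](O[Si](CC)(CC)CC)[C@]3(C)C=C | intermediate
29 | (5Z)-5-iodoalkene | C[C@]1(O)C(=O)O[C@@H](/C=C(\I)C)[C@]12OC(C)(C)O[C@H]2[C@H]3[C@@H](C)[C@@H](O[Si](C)(C)C(C)(C)C)C[C@H](O[Si](CC)(CC)CC)[C@]3(C)C=C | intermediate
30 | (5Z)-triene | C[C@]1(O)C(=O)O[C@@H](/C=C(\CC=C)C)[C@]12OC(C)(C)O[C@H]2[C@H]3[C@@H](C)[C@@H](O[Si](C)(C)C(C)(C)C)C[C@H](O[Si](CC)(CC)CC)[C@]3(C)C=C | intermediate
31 | (2Z,5Z)-macrocycle | C1/C=C\[C@@]2(C)[C@@H](O[Si](CC)(CC)CC)C[C@H](O[Si](C)(C)C(C)(C)C)[C@H](C)[C@@H]2[C@@H]2OC(C)(C)O[C@]32[C@@](C)(O)C(=O)O[C@H]3/C=C1/C | intermediate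
32 | 8,9,14,17-tetrol 12-O-TBS macrocyclic diene | C1/C=C\[C@@]2(C)[C@@H](O)C[C@H](O[Si](C)(C)C(C)(C)C)[C@H](C)[C@@H]2[C@H](O)[C@@]3(O)[C@@](C)(O)C(=O)O[C@H]3/C=C1/C | intermediate
33 | (5R,6S)-5,6-epoxide | C1/C=C\[C@@]2(C)[C@@H](O)C[C@H](O[Si](C)(C)C(C)(C)C)[C@H](C)[C@@H]2[C@H](O)[C@@]3(O)[C@@](C)(O)C(=O)O[C@H]3[C@@H]4O[C@@]41C | intermediate
34 | (2R,3S)-2,3-diol | C1[C@H](O)[C@H](O)[C@@]2(C)[C@@H](O)C[C@H](O[Si](C)(C)C(C)(C)C)[C@H](C)[C@@H]2[C@H](O)[C@@]3(O)[C@@](C)(O)C(=O)O[C@H]3[C@@H]4O[C@@]41C | intermediate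
35 | 2,3,9,14-tetraacetate 12-O-TBS ether | C1[C@H](OC(C)=O)[C@H](OC(C)=O)[C@@]2(C)[C@@H](OC(C)=O)C[C@H](O[Si](C)(C)C(C)(C)C)[C@H](C)[C@@H]2[C@H](OC(C)=O)[C@@]3(O)[C@@](C)(O)C(=O)O[C@H]3[C@@H]4O[C@@]41C | intermediate
36 | CNP0287149.1 (1R,2R,3S,5R,6S,7S,8S,9S,10S,11R,12S,14S,17R) | CC(=O)O[C@H]1C[C@@]2(C)O[C@H]2[C@@H]2OC(=O)[C@](C)(O)[C@]2(O)[C@@H](OC(C)=O)[C@H]2[C@@H](C)[C@@H](O)C[C@H](OC(C)=O)[C@]2(C)[C@H]1OC(C)=O | target

**Step count and risks**
Total: 32 steps, all in one linear sequence from geranyl acetate; longest linear sequence 32 steps.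

Step 21 (key step). What may go wrong: the α-lithio carbamate or sec-butyllithium attacks the neighbouring vinyl epoxide, or the carbamoyl group transfers to the γ-carbon, before the desired 1,2-shift. Fallback: separate the carbanion chemistry from the epoxide. Chlorohydrin 20 is silylated (TMSCl, imidazole) to the C7 trimethylsilyl ether F1. s-BuLi/TMEDA then effects the carbamoyl shift to the α-hydroxy amide F2 with the electrophile still masked. K2CO3/MeOH removes the silyl group and closes the epoxide to the neutral epoxy α-hydroxy amide F3, and camphorsulfonic acid in wet THF converts it to lactone 25.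

Step 5. What may go wrong: loss of the wrong proton from the C11 cation (exocyclic or tetrasubstituted alkene isomers), or capture of the allylic cation at its vinyl terminus. Fallback: a titanocene(III) radical cyclisation. Epoxy alcohol 3 is protected as the TBS ether F4, and Cp2TiCl (Mn, collidine·HCl) cyclises it to the exocyclic alkene F5. Acid-mediated isomerisation gives the endocyclic alkene F6 and fluoride gives the diol F7. Selective TEMPO/PhI(OAc)2 oxidation of the primary alcohol gives the hydroxy aldehyde F8, and Takai–Lombardo methylenation gives 6.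

Step 27. What may go wrong: oligomerisation, or failure of the hindered C1 vinyl group to engage, because of the strain of the ring being closed. Fallback: a pinacol macrocyclisation that also installs the 2,3-diol. In iodoalkene 29 the C1 vinyl group is cleaved (OsO4/NaIO4) to the C2 aldehyde F9. Stille coupling with (Z)-tributyl(2-ethoxyvinyl)stannane gives the dienol ether F10, and mild hydrolysis gives the dialdehyde F11. SmI2 pinacol cyclisation gives the macrocyclic 2,3-cis-diol F12, PPTS/MeOH gives the desilylated diene F13, and m-CPBA epoxidation of C5=C6 returns to 34.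

**Further compounds**
F1 | step 21 | C7 trimethylsilyl ether of 20 | C[C@@H](OC(=O)N(CC)CC)/C([C@H](O[Si](C)(C)C)CCl)=C/[C@H]1[C@@H](C)[C@@H](O[Si](C)(C)C(C)(C)C)C[C@H](O[Si](CC)(CC)CC)[C@]1(C)C=C
F2 | step 21 | (17R)-α-hydroxy amide, C7 silyl ether chloride | C[C@](O)(C(=O)N(CC)CC)/C([C@H](O[Si](C)(C)C)CCl)=C/[C@H]1[C@@H](C)[C@@H](O[Si](C)(C)C(C)(C)C)C[C@H](O[Si](CC)(CC)CC)[C@]1(C)C=C
F3 | step 21 | neutral epoxy α-hydroxy amide | C[C@](O)(C(=O)N(CC)CC)/C([C@H]2CO2)=C/[C@H]1[C@@H](C)[C@@H](O[Si](C)(C)C(C)(C)C)C[C@H](O[Si](CC)(CC)CC)[C@]1(C)C=C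
F4 | step 5 | TBS ether of 3 | CC(=O)OC/C=C(\C)CC[C@H]1O[C@]1(C)CO[Si](C)(C)C(C)(C)C
F5 | step 5 | exocyclic (C11=C20) cyclohexanol, C2–OTBS | CC(=O)OC[C@H]1C(=C)CC[C@@H](O)[C@]1(C)CO[Si](C)(C)C(C)(C)C
F6 | step 5 | endocyclic (Δ11) cyclohexenol, C2–OTBS | CC(=O)OC[C@H]1C(C)=CC[C@@H](O)[C@]1(C)CO[Si](C)(C)C(C)(C)C
F7 | step 5 | C2,C14-diol | CC(=O)OC[C@H]1C(C)=CC[C@@H](O)[C@]1(C)CO
F8 | step 5 | C2 aldehyde, 14β-OH | CC(=O)OC[C@H]1C(C)=CC[C@@H](O)[C@]1(C)C=O
F9 | step 27 | C2 aldehyde of 29 | C[C@]1(O)C(=O)O[C@@H](/C=C(\I)C)[C@]12OC(C)(C)O[C@H]2[C@H]3[C@@H](C)[C@@H](O[Si](C)(C)C(C)(C)C)C[C@H](O[Si](CC)(CC)CC)[C@]3(C)C=O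
F10 | step 27 | (Z)-dienol ethyl ether aldehyde | C[C@]1(O)C(=O)O[C@@H](/C=C(\C=C/OCC)C)[C@]12OC(C)(C)O[C@H]2[C@H]3[C@@H](C)[C@@H](O[Si](C)(C)C(C)(C)C)C[C@H](O[Si](CC)(CC)CC)[C@]3(C)C=O
F11 | step 27 | C2,C3-dialdehyde | C[C@]1(O)C(=O)O[C@@H](/C=C(\CC=O)C)[C@]12OC(C)(C)O[C@H]2[C@H]3[C@@H](C)[C@@H](O[Si](C)(C)C(C)(C)C)C[C@H](O[Si](CC)(CC)CC)[C@]3(C)C=O
F12 | step 27 | macrocyclic 2,3-diol, acetonide, TES, TBS | C1[C@H](O)[C@H](O)[C@@]2(C)[C@@H](O[Si](CC)(CC)CC)C[C@H](O[Si](C)(C)C(C)(C)C)[C@H](C)[C@@H]2[C@@H]2OC(C)(C)O[C@]32[C@@](C)(O)C(=O)O[C@H]3/C=C1/C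
F13 | step 27 | macrocyclic 2,3,8,9,14,17-hexol 12-O-TBS (5Z)-alkene | C1[C@H](O)[C@H](O)[C@@]2(C)[C@@H](O)C[C@H](O[Si](C)(C)C(C)(C)C)[C@H](C)[C@@H]2[C@H](O)[C@@]3(O)[C@@](C)(O)C(=O)O[C@H]3/C=C1/C
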